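**Plan**
- Retrosynthetic cuts, in order: the two bonds from the cyclopropane CH2 (C6) to C1 and C5 of the bicyclo[3.1.0]hexane, which leaves a C1=C5 cyclopentene. Then the aryl–C2 bond, then a temporary C5–O(aryl) ether bond, and last the C4–Br bond of the arene.
- Enabling feature: the phenol oxygen is ortho to the aryl–C2 bond, and the C1–C5 edge of the three-membered ring is a masked alkene. O–C(ar)–C(ar)–C2–C1=C5 is therefore the six-atom array that an aromatic Claisen rearrangement leaves behind.
- Forward order: the benzene ring and the five-membered ring are bought. The phenol is brominated, the enone is reduced, and the two halves are tied through O–C5. The [3,3] shift then trades this tether for the aryl–C2 bond, and the three-membered ring is closed last.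
- Stereochemistry: one carbinol centre comes from CBS catalysis and is inverted in the Mitsunobu step. It is relayed suprafacially to quaternary C2 in the [3,3] shift, and C2 sets C1 and C5 together in one phenoxide-directed methylene transfer.

Key step: step 4

Assumption: the CBS reduction of 3 is taken to follow the usual model, with the methyl-bearing alkenyl arm as the large group; if the opposite alcohol forms, the enantiomeric catalyst is used.

Step 1
Reactants: 1 2-bromo-3-methylphenol
Product: 2 2,4-dibromo-3-methylphenol
Conditions: NBS (1.0 equiv), MeCN, −20 → 0 °C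
Reagents that add atoms: N-bromosuccinimide, O=C1CCC(=O)N1Br
Why: Electrophilic aromatic bromination with NBS in acetonitrile is the para-selective protocol for phenols; C4 is para to OH and ortho to CH3, and one equivalent at low temperature should limit attack at the likewise activated C6 and overbromination.

Step 2
Reactants: 3 2,3-dimethylcyclopent-2-en-1-one
Product: 4 (1R)-2,3-dimethylcyclopent-2-en-1-ol
Conditions: (S)-Me-CBS (10 mol %), BH3·SMe2, THF, −20 °C; MeOH quench
Reagents that add atoms: none
Why: In this Corey–Bakshi–Shibata reduction the ketone should bind to the catalyst boron with the methyl-bearing alkenyl arm as the large group, so hydride from the coordinated borane reaches one carbonyl face and sets the (R)-carbinol centre, and 1,2-reduction should be clean because the tetrasubstituted alkene resists hydroboration at this temperature.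

Step 3
Reactants: 2 2,4-dibromo-3-methylphenol; 4 (1R)-2,3-dimethylcyclopent-2-en-1-ol
Product: 5 1,3-dibromo-4-{[(1S)-2,3-dimethylcyclopent-2-en-1-yl]oxy}-2-methylbenzene
Conditions: PPh3, DIAD, PhMe, −20 → 0 °C
Reagents that add atoms: none
Why: In this Mitsunobu etherification the acidic dibromophenol displaces the oxyphosphonium group of 4 by SN2 with inversion, (R) to (S), while the fully substituted γ-carbon blocks the SN2' path and toluene at low temperature holds back ionisation.

Step 4
Reactants: 5 1,3-dibromo-4-{[(1S)-2,3-dimethylcyclopent-2-en-1-yl]oxy}-2-methylbenzene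
Product: 7 2,4-dibromo-6-[(1R)-1,2-dimethylcyclopent-2-en-1-yl]-3-methylphenol, via ortho-dienone 6 (not isolated)
Conditions: Eu(fod)3 (10 mol %), NaHCO3, PhMe, 80 °C
Reagents that add atoms: none
Why: Eu(III) coordination to the ether oxygen polarises the bond from oxygen to the carbinol carbon C1', and 5 should pass through a concerted, asynchronous [3,3] shift in which the free ortho carbon of the arene bonds to the methyl-bearing alkene terminus C3' while C1'–O breaks, giving ortho-dienone 6, which enolises at once to phenol 7. The closest known reaction types are the Eu(fod)3-catalysed aromatic Claisen rearrangement of enantioenriched cycloalk-2-enyl aryl ethers with 1,3-chirality transfer, and the Claisen rearrangement of γ,γ-disubstituted allyl aryl ethers that gives aryl-bearing quaternary carbons. No ring is closed; only a six-membered cyclic transition state is passed, and the O–C1' tether is removed in the same event. The new quaternary centre is controlled by the (S)-C1'–O centre, because the arene hangs from one face of the cyclopentene and can reach C3' on that face only (suprafacial, chair or boat alike), so (S)-5 should give (R)-7. Regioselectivity is secured by the substrate, since bromine occupies the second ortho position and the para position, and the ortho bromine turns the O-alkyl group towards the free ortho C–H. The pericyclic path must also outrun ionisation and elimination, which the non-polar solvent, the weak Lewis acid and the NaHCO3 buffer are chosen to favour, and the shift leaves the alkene exactly at the later C1=C5 edge with the free OH beside it for step 5.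

Step 5
Reactants: 7 2,4-dibromo-6-[(1R)-1,2-dimethylcyclopent-2-en-1-yl]-3-methylphenol
Product: 9 2,4-dibromo-6-[(1S,2R,5R)-1,2-dimethylbicyclo[3.1.0]hexan-2-yl]-3-methylphenol, via iodomethylzinc phenoxide 8 (not isolated)
Conditions: Et2Zn, then CH2I2, CH2Cl2, −10 °C → rt; aq NaHCO3/EDTA work-up
Reagents that add atoms: diiodomethane, ICI
Why: In this phenol-directed Furukawa-type Simmons–Smith cyclopropanation Et2Zn deprotonates the OH and exchange with CH2I2 gives the electron-poor, hence strongly electrophilic, aryloxy(iodomethyl)zinc 8, whose carbenoid carbon is held over the alkene face bearing the aryl group, so CH2 should be delivered syn to the arene and set C1 (S) and C5 (R) together in a necessarily cis ring fusion, while the aryl bromides are inert to the zinc reagents.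

**Compound list**
1 | 2-bromo-3-methylphenol | Cc1cccc(O)c1Br | starting material
2 | 2,4-dibromo-3-methylphenol | Cc1c(Br)ccc(O)c1Br | intermediate
3 | 2,3-dimethylcyclopent-2-en-1-one | CC1=C(C)C(=O)CC1 | starting material
4 | (1R)-2,3-dimethylcyclopent-2-en-1-ol | O[C@@H]1CCC(C)=C1C | intermediate
5 | 1,3-dibromo-4-{[(1S)-2,3-dimethylcyclopent-2-en-1-yl]oxy}-2-methylbenzene | Cc1c(Br)ccc(O[C@H]2CCC(C)=C2C)c1Br | intermediate
6 | 2,4-dibromo-6-[(1S)-1,2-dimethylcyclopent-2-en-1-yl]-3-methylcyclohexa-2,4-dien-1-one (same spatial arrangement at the quaternary carbon as in 7, descriptor changed by CIP priority only; ring CH epimer undefined and erased on enolisation) | O=C1C(Br)=C(C)C(Br)=CC1[C@]2(C)CCC=C2C | intermediate (not isolated)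
7 | 2,4-dibromo-6-[(1R)-1,2-dimethylcyclopent-2-en-1-yl]-3-methylphenol | Cc1c(Br)cc([C@]2(C)CCC=C2C)c(O)c1Br | intermediate
8 | iodomethylzinc 2,4-dibromo-6-[(1R)-1,2-dimethylcyclopent-2-en-1-yl]-3-methylphenoxide | Cc1c(Br)cc([C@]2(C)CCC=C2C)c(O[Zn]CI)c1Br | intermediate (not isolated)
9 | 2,4-dibromo-6-[(1S,2R,5R)-1,2-dimethylbicyclo[3.1.0]hexan-2-yl]-3-methylphenol | Cc1c(Br)cc([C@]2(C)CC[C@@H]3C[C@@]32C)c(O)c1Br | target

Total step count: 5
Longest linear sequence: 4 (steps 2, 3, 4, 5, or equally steps 1, 3, 4, 5)

**Steps most likely to fail**

**1. Step 4.**
- What may go wrong: heterolysis of the doubly activated allylic C–O bond may outrun the concerted shift. The ion pair could then recombine at the less hindered allyl terminus or with loss of configuration. The phenol could also be eliminated from the ring.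
- Fallback (sets out from 4, returns at 9): the same aryl–C2 bond is made intermolecularly by copper-mediated anti-SN2' allylic arylation, and both bromines are added last.
- Alcohol 4 is esterified with picolinic acid (DCC, DMAP) to give (1R)-2,3-dimethylcyclopent-2-en-1-yl pyridine-2-carboxylate F1.
- Commercial 2-bromo-5-methylanisole and magnesium give (2-methoxy-4-methylphenyl)magnesium bromide F2.
- With CuBr·SMe2 in THF, F2 should displace the magnesium-chelated picolinate of F1 at the γ-carbon, anti to the leaving group. This gives 1-[(1R)-1,2-dimethylcyclopent-2-en-1-yl]-2-methoxy-4-methylbenzene F3.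
- Acid-free demethylation with NaSEt in hot DMF gives 2-[(1R)-1,2-dimethylcyclopent-2-en-1-yl]-5-methylphenol F4.
- Phenol-directed Simmons–Smith cyclopropanation gives 2-[(1S,2R,5R)-1,2-dimethylbicyclo[3.1.0]hexan-2-yl]-5-methylphenol F5.
- Two equivalents of NBS with catalytic diisopropylamine fill the only two activated free positions, para and ortho to OH, to give 9.

**2. Step 3.**
- What may go wrong: the oxyphosphonium salt may ionise in part to the 1,2-dimethylcyclopentenyl cation, which erodes the configuration. It may also lose a proton to give the diene.
- Fallback (sets out from 3, returns at 5): the ether is made with net retention through a π-allylpalladium complex instead of by SN2 inversion.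
- Reduction of 3 with the (R)-configured oxazaborolidine and borane gives (1S)-2,3-dimethylcyclopent-2-en-1-ol F6.
- Methyl chloroformate and pyridine give (1S)-2,3-dimethylcyclopent-2-en-1-yl methyl carbonate F7.
- Tsuji–Trost O-allylation of phenol 2 with F7 (Pd2(dba)3, phosphine, THF, 0 °C) proceeds by ionisation with inversion, followed by phenoxide attack anti to palladium at the less substituted allyl terminus. This should give 5 with overall retention.

**3. Step 5.**
- What may go wrong: methylene transfer to the trisubstituted alkene next to the quaternary carbon may be slow. Untethered carbenoid may then attack the other face. Zinc iodide may also promote attack of the acidic dibromophenol on the alkene or on the new cyclopropane.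
- Fallback (sets out from 4, returns at 9): the order of events is changed, so the cyclopropane is built on a less acidic phenol that is unhindered at oxygen, and the second bromine comes last.
- Mitsunobu coupling of 4 with commercial 4-bromo-3-methylphenol gives 1-bromo-4-{[(1S)-2,3-dimethylcyclopent-2-en-1-yl]oxy}-2-methylbenzene F8.
- The Claisen rearrangement gives 4-bromo-2-[(1R)-1,2-dimethylcyclopent-2-en-1-yl]-5-methylphenol F9. Here regiochemistry rests on the crowding of the position between O and CH3.
- Directed Simmons–Smith cyclopropanation gives 4-bromo-2-[(1S,2R,5R)-1,2-dimethylbicyclo[3.1.0]hexan-2-yl]-5-methylphenol F10.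
- Amine-mediated ortho-bromination (NBS, catalytic i-Pr2NH, CH2Cl2) at the single free activated position gives 9 under non-acidic conditions.

**Further compounds**
F1 | step 4 | (1R)-2,3-dimethylcyclopent-2-en-1-yl pyridine-2-carboxylate | O=C(O[C@@H]1CCC(C)=C1C)c1ccccn1
F2 | step 4 | (2-methoxy-4-methylphenyl)magnesium bromide | COc1cc(C)ccc1[Mg]Br
F3 | step 4 | 1-[(1R)-1,2-dimethylcyclopent-2-en-1-yl]-2-methoxy-4-methylbenzene | COc1cc(C)ccc1[C@]2(C)CCC=C2C
F4 | step 4 | 2-[(1R)-1,2-dimethylcyclopent-2-en-1-yl]-5-methylphenol | Cc1ccc([C@]2(C)CCC=C2C)c(O)c1
F5 | step 4 | 2-[(1S,2R,5R)-1,2-dimethylbicyclo[3.1.0]hexan-2-yl]-5-methylphenol | Cc1ccc([C@]2(C)CC[C@@H]3C[C@@]32C)c(O)c1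
F6 | step 3 | (1S)-2,3-dimethylcyclopent-2-en-1-ol | O[C@H]1CCC(C)=C1C
F7 | step 3 | (1S)-2,3-dimethylcyclopent-2-en-1-yl methyl carbonate | COC(=O)O[C@H]1CCC(C)=C1C
F8 | step 5 | 1-bromo-4-{[(1S)-2,3-dimethylcyclopent-2-en-1-yl]oxy}-2-methylbenzene | Cc1cc(O[C@H]2CCC(C)=C2C)ccc1Br
F9 | step 5 | 4-bromo-2-[(1R)-1,2-dimethylcyclopent-2-en-1-yl]-5-methylphenol | Cc1cc(O)c([C@]2(C)CCC=C2C)cc1Br
F10 | step 5 | 4-bromo-2-[(1S,2R,5R)-1,2-dimethylbicyclo[3.1.0]hexan-2-yl]-5-methylphenol | Cc1cc(O)c([C@]2(C)CC[C@@H]3C[C@@]32C)cc1Br
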